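We begin at the late end of the flask: substrate stands on the left of every step, so we ask how its charge has been divided by the time the steps stop.

    substrate + reagent + by-product → target + 2 by-product (k1 = 0.20 M⁻² s⁻¹)
    substrate + reagent → target + by-product (k2 = 7.5 × 10⁻⁶ M⁻¹ s⁻¹)
    substrate + target → side product (k3 = 0.015 M⁻¹ s⁻¹)

substrate 0.86 M; reagent 1.50 equiv; time 6.0 min

- target at 6.0 min, in percent of the substrate charged
- side product at 6.0 min, in percent of the substrate charged

The uncatalysed step gives substrate a half-life of 20 h, far longer than the 6.0 min of the run, so we let it merely seed by-product. Substrate then has two ways to go, the autocatalytic step and the side step. While the side step stays small, [target] stays close to [by-product], and these two concentrations cancel when we divide one rate by the other. What remains is the autocatalytic constant times [reagent], against the side-step constant. We take [reagent] halfway through the substrate, 0.860 M, which gives 0.172 M⁻¹ s⁻¹ against 0.015 M⁻¹ s⁻¹. Their ratio is the side share, side product formed per by-product formed, 0.0872; its inverse is a selectivity factor. Each side product takes one substrate and one target, so if the substrate is used up, we reckon target 84.0% and side product 16.0%.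

The forecast, slightly different from our figures, says 84.5% and 15.5%, holding that “the target no longer changes because the side reaction needs substrate”.

The flask gives 84.5% and 15.5%, and its substrate already stands at 0% after 3.00 min. Its side product per by-product reads 0.0840, beside our 0.0872. For the neighbour charged with 0.34 M of substrate, the same reckoning puts halfway [reagent] at 0.340 M and the side share at 0.221, higher than in the first flask. That neighbour reads 0.172, with target 61.2%, side product 25.4% and substrate 13.4% still there at 6.00 min.

Its constants stand for no real mixture; the rest is arithmetic.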